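(The earlier runs and the new flask come from a simulation with constants of no real substance, noise included.)

Monomer in chains is what the average counts, divided by the chains begun, and the runs show the first but not the second.

the same everywhere: pre-initiator 0.37 mM

| run | free monomer | remark | time |
|---|---|---|---|
| north-west | 12 mM | the very flask that is asked about, followed so far |  |
| west | 24 mM | run made earlier |  |
| flask | 12 mM |  | 10 min |

north-west run (percent of the free monomer charged)

| time / s | monomer in chains / % | free monomer / % |
|---|---|---|
| 15.0 | 0 | 99.7 |
| 30.0 | 0.2 | 100.5 |
| 50.0 | 0 | 100.2 |
| 60.0 | 0.1 | 100.2 |
| 80.0 | 0.1 | 98.5 |
| 90.0 | 0 | 100.2 |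
| 120 | 0 | 98.4 |

west run (percent of the free monomer charged)

| time / min | monomer in chains / % | free monomer / % |
|---|---|---|
| 0.500 | 0 | 99.3 |
| 1.00 | 0.8 | 99.5 |
| 1.50 | 0.3 | 99.0 |
| 2.50 | 1.3 | 97.5 |
| 3.00 | 2.4 | 98.0 |
| 4.00 | 3.7 | 95.5 |

(each reading ± 0.5 percentage points)

- whether the average number of monomer units in a chain (chains begun, living or dead) reaches 3.0 by 10 min (yes / no)
- average number of monomer units in a chain (chains begun, living or dead) at 10 min

- the average divides the monomer in chains by the number of chains begun, living and dead together
- the earlier runs do not show the number of chains; that part of a forecast is a guess

I took each chain to begin from one pre-initiator, so that the pre-initiator charge caps the chains begun. I therefore defined the safe conversion x*, the share of the free monomer charged that must stand in chains for the average to reach 3.0 with chains begun equal to the whole charge: 9.25 %. In the west run x* is 4.62 %, and its last reading of 3.7 % stands below that.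

The west readings rose about as time squared, which carried to 10 min gave 23.1 %, and a rate first order in monomer puts the same percentage in the flask. The same curve put 0.925 % at the last north-west reading, which showed 0 % with a scatter of 0.5 percentage points, so I also took a rate second order in monomer, giving 11.6 %. Even that is more than x*, so I expected the flask to reach the length, the lower estimate giving an average of at least 3.75 if the whole pre-initiator charge began chains.

The forecast said yes, with an average of 9, adding “the chain count is unseen, so this is uncertain”. The flask gave yes, with 10.0.

    free monomer + initiator → living end + monomer in chains (k = 53.0 /M/min)
    free monomer + living end → monomer in chains + living end, rate k2*[living end]*[free monomer] (k = 280 /M/min)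
    monomer in chains + living end → free monomer + living end, rate k3*[living end] as long as [monomer in chains] is above zero (k = 1.30 /min)
    2 initiator → spent initiator (k = 1100 /M/min)
    pre-initiator → initiator (k = 0.100 /min)

At 10.0 min the flask held 15.5 % in chains, more than x*, and its average was twice the floor of 5.03, with the living end at 0.186 mM, half of the pre-initiator charge. At that moment in the flask, growth used free monomer 38 times as fast as the starting of chains did, and monomer in chains was made 2.24 times as fast as it was used up.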